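The five-membered ring is disconnected at C2–C3 and C1–C5 (spiro[4.5]decane numbering: C1 carbinol, C3 isopropenyl-bearing carbon, C5 spiro carbon). Both bonds are formed in one operation by a Lewis-acid formal (3+2) annulation between an enantiopure spiro vinylcyclopropane, built on the α′-carbon of 3-ethoxycyclohexenone, and the silyl enol ether of acetaldehyde. The step exploits that C5 is the α-carbon of a masked ketone (C6) of the six-membered ring, C3 is allylic and C1 is an aldol carbinol: the cyclopropane acts as a C3(+)/C5(−) dipole, the enol ether as a C2(−)/C1(+) unit. The vinylogous ester then gives the C6-methyl enone, and the C1 oxygen steers the C10 methyl.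

Key step: step 5

Assumption: the L-fructose-derived enantiomer of the Shi ketone is taken to be the one that gives the (S)-epoxide; compounds 3 to 6 are carried as epimer mixtures at the ring or spiro carbon, which becomes trigonal in step 5.

Step 1
Reactants: 1 3-ethoxycyclohex-2-en-1-one; 2 1-bromo-3-methylbut-2-ene
Product: 3 3-ethoxy-6-(3-methylbut-2-en-1-yl)cyclohex-2-en-1-one (racemic)
Conditions: LiN(i-Pr)2, THF, −78 °C; then 2, −78 → 0 °C
Reagents that add atoms: none
Why: Kinetic deprotonation of the vinylogous ester occurs at the α′-carbon and the lithium enolate is alkylated by the allylic bromide (Stork–Danheiser alkylation, SN2); the new stereocentre is racemic and becomes trigonal again in step 5.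

Step 2
Reactants: 3 3-ethoxy-6-(3-methylbut-2-en-1-yl)cyclohex-2-en-1-one
Product: 4 6-{[(2S)-3,3-dimethyloxiran-2-yl]methyl}-3-ethoxycyclohex-2-en-1-one (both epimers at the ring carbon)
Conditions: ent-Shi ketone (L-fructose-derived, cat.), KHSO5, K2CO3, Bu4NHSO4, MeCN–CH2(OMe)2–aq. buffer (pH 10.5), 0 °C
Reagents that add atoms: potassium peroxymonosulfate, [K+].[O-]S(=O)(=O)OO
Why: Shi asymmetric epoxidation: the chiral dioxirane attacks the electron-rich trisubstituted alkene (not the push–pull enol-ether C=C) through a spiro transition state, and the ketone enantiomer is chosen to set the (S)-configured epoxide CH carbon.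

Step 3
Reactants: 4 6-{[(2S)-3,3-dimethyloxiran-2-yl]methyl}-3-ethoxycyclohex-2-en-1-one
Product: 5 (1S)-6-ethoxy-1-(2-hydroxypropan-2-yl)spiro[2.5]oct-5-en-4-one (spiro-carbon epimers)
Conditions: LiN(i-Pr)2, THF, −78 → 0 °C; H2O
Reagents that add atoms: none
Why: The α′-enolate opens the epoxide intramolecularly at its secondary carbon (3-exo-tet enolate alkylation, favoured over the four-membered alternative) with inversion, so the epoxide stereocentre becomes the cyclopropane CH stereocentre.

Step 4
Reactants: 5 (1S)-6-ethoxy-1-(2-hydroxypropan-2-yl)spiro[2.5]oct-5-en-4-one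
Product: 6 (1R)-6-ethoxy-1-(prop-1-en-2-yl)spiro[2.5]oct-5-en-4-one (spiro-carbon epimers)
Conditions: Burgess reagent, PhMe, 60 °C
Reagents that add atoms: none
Why: Burgess dehydration (syn elimination) of the tertiary alcohol can only use a methyl hydrogen, since the alternative would be a strained alkylidenecyclopropane, and gives the isopropenyl donor group without touching the stereocentre.

Step 5
Reactants: 6 (1R)-6-ethoxy-1-(prop-1-en-2-yl)spiro[2.5]oct-5-en-4-one; 7 trimethyl(vinyloxy)silane
Product: 9 (1R,3R,5S)-8-ethoxy-1-hydroxy-3-(prop-1-en-2-yl)spiro[4.5]dec-7-en-6-one, via titanium dienolate aldehyde 8 (not isolated)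
Conditions: TiCl4, CH2Cl2, −78 → −40 °C; aq. NaHCO3
Reagents that add atoms: none
Why: Proposed new method: TiCl4 bound to the vinylogous-ester carbonyl polarises the cyclopropane bond between the allylic carbon and the spiro carbon, so that the enol silane opens the ring at the allylic carbon in an SN2-type homo-conjugate attack (C2–C3 bond, inversion at C3); after loss of Me3SiCl the titanium dienolate adds to the liberated aldehyde in an intramolecular aldol (C1–C5 bond, creating the spiro quaternary carbon). The closest known reaction type is the Lewis-acid formal (3+2) annulation of donor–acceptor cyclopropanes with enol silyl ethers, established for cyclopropane-1,1-diesters and extended here to a mono-acyl spiro vinylcyclopropane. The five-membered ring closes in a 5-(enolexo)-exo-trig mode. C3 follows stereospecifically from 6 by inversion, while C1 and C5 are set in the aldol: a closed, titanium-bridged transition state places the new C–O bond syn to the ring carbonyl, and a chair-like fold with pseudo-equatorial isopropenyl puts OH cis to isopropenyl. The step needs attack at the ring carbon and not at the alkene terminus (favoured because cleavage of that bond is coupled to the acceptor), C-closure instead of O-closure of the zwitterion (the dihydrofuran from O-closure can re-ionise under TiCl4), and no free allyl cation (low temperature) so that enantiopurity is kept.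

Step 6
Reactants: 9 (1R,3R,5S)-8-ethoxy-1-hydroxy-3-(prop-1-en-2-yl)spiro[4.5]dec-7-en-6-one
Product: 11 (1R,3R,5R)-1-hydroxy-6-methyl-3-(prop-1-en-2-yl)spiro[4.5]dec-6-en-8-one, via tertiary carbinol adduct 10 (not isolated)
Conditions: MeLi, CeCl3, THF, −78 °C; then 1 M HCl, THF, 0 °C
Reagents that add atoms: methyllithium, C[Li]; water, O
Why: 1,2-Addition of the methyl nucleophile to the vinylogous-ester carbonyl followed by acid hydrolysis of the enol ether with allylic transposition (Stork–Danheiser sequence) gives the β-methyl enone, with no stereocentre affected.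

Step 7
Reactants: 11 (1R,3R,5R)-1-hydroxy-6-methyl-3-(prop-1-en-2-yl)spiro[4.5]dec-6-en-8-one
Product: 13 (1R,3R,5S)-1-hydroxy-6-methyl-3-(prop-1-en-2-yl)spiro[4.5]deca-6,9-dien-8-one, via bis-silyl dienol ether 12 (not isolated)
Conditions: LiN(i-Pr)2, Me3SiCl, THF, −78 °C; Pd(OAc)2, MeCN, rt; then 0.5 M HCl, THF, 0 °C
Reagents that add atoms: none
Why: Kinetic α′-enolisation gives the cross-conjugated silyl dienol ether, which Pd(OAc)2 dehydrogenates (Saegusa–Ito oxidation) to the cross-conjugated dienone; the O-silyl group on the carbinol is removed on acidic work-up.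

Step 8
Reactants: 13 (1R,3R,5S)-1-hydroxy-6-methyl-3-(prop-1-en-2-yl)spiro[4.5]deca-6,9-dien-8-one
Product: 15 (1S,3R,5S)-1-hydroxy-6-methyl-3-(prop-1-en-2-yl)spiro[4.5]deca-6,9-dien-8-one, via inverted formate 14 (not isolated)
Conditions: HCO2H, PPh3, i-PrO2CN=NCO2i-Pr, THF, 0 °C → rt; then KHCO3, MeOH, 0 °C
Reagents that add atoms: formic acid, OC=O
Why: Mitsunobu reaction: the small, acidic formate should displace the oxyphosphonium group by SN2 with inversion at C1, approaching past the flat sp2 C10–H, and the formate is then cleaved by mild methanolysis without a strong base.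

Step 9
Reactants: 15 (1S,3R,5S)-1-hydroxy-6-methyl-3-(prop-1-en-2-yl)spiro[4.5]deca-6,9-dien-8-one
Product: 16 (1S,3R,5S,10S)-1-hydroxy-6,10-dimethyl-3-(prop-1-en-2-yl)spiro[4.5]dec-6-en-8-one
Conditions: AlMe3, CH2Cl2, −78 → −30 °C; aq. potassium sodium tartrate
Reagents that add atoms: trimethylaluminium, C[Al](C)C
Why: Alkoxide-directed conjugate addition: the aluminium alkoxide at C1 should deliver a methyl group to the adjacent unsubstituted β-carbon C10 (C6 is blocked by its methyl group) on the face that carries C1, which sets C10 with methyl cis to C1.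

Step 10
Reactants: 16 (1S,3R,5S,10S)-1-hydroxy-6,10-dimethyl-3-(prop-1-en-2-yl)spiro[4.5]dec-6-en-8-one; 17 3-methylbut-2-enoyl chloride
Product: 18 (1S,3R,5S,10S)-6,10-dimethyl-8-oxo-3-(prop-1-en-2-yl)spiro[4.5]dec-6-en-1-yl 3-methylbut-2-enoate
Conditions: pyridine, DMAP (cat.), CH2Cl2, 0 °C → rt
Reagents that add atoms: none
Why: DMAP-catalysed acylation of the secondary alcohol proceeds with retention at C1, and the weak base avoids deconjugation of the acyl group through a vinylketene.

Step 11
Reactants: 18 (1S,3R,5S,10S)-6,10-dimethyl-8-oxo-3-(prop-1-en-2-yl)spiro[4.5]dec-6-en-1-yl 3-methylbut-2-enoate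
Product: 19 (1S,3R,5S,9S,10R)-9-(acetyloxy)-6,10-dimethyl-8-oxo-3-(prop-1-en-2-yl)spiro[4.5]dec-6-en-1-yl 3-methylbut-2-enoate (target)
Conditions: Mn(OAc)3·2H2O, benzene, reflux (Dean–Stark)
Reagents that add atoms: manganese triacetate, CC(=O)O[Mn](OC(C)=O)OC(C)=O
Why: α′-Acetoxylation of the enone with Mn(OAc)3 goes through the manganese enolate at C9, the only enolisable α-carbon, and acetate should be delivered anti to the neighbouring C10 methyl to give the trans (9S,10R) arrangement.

Compound list
1 | 3-ethoxycyclohex-2-en-1-one | CCOC1=CC(=O)CCC1 | starting material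
2 | 1-bromo-3-methylbut-2-ene | CC(C)=CCBr | starting material
3 | 3-ethoxy-6-(3-methylbut-2-en-1-yl)cyclohex-2-en-1-one (racemic) | CCOC1=CC(=O)C(CC=C(C)C)CC1 | intermediate
4 | 6-{[(2S)-3,3-dimethyloxiran-2-yl]methyl}-3-ethoxycyclohex-2-en-1-one (ring-carbon epimers) | CCOC1=CC(=O)C(C[C@@H]2OC2(C)C)CC1 | intermediate
5 | (1S)-6-ethoxy-1-(2-hydroxypropan-2-yl)spiro[2.5]oct-5-en-4-one (spiro-carbon epimers) | CC(C)(O)[C@H]1CC12C(=O)C=C(OCC)CC2 | intermediate
6 | (1R)-6-ethoxy-1-(prop-1-en-2-yl)spiro[2.5]oct-5-en-4-one (spiro-carbon epimers) | C=C(C)[C@H]1CC12C(=O)C=C(OCC)CC2 | intermediate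
7 | trimethyl(vinyloxy)silane | C=CO[Si](C)(C)C | starting material
8 | trichlorotitanium dienolate of 3-ethoxy-6-[(2R)-4-oxo-2-(prop-1-en-2-yl)butyl]cyclohex-2-en-1-one | CCOC1=CC(O[Ti](Cl)(Cl)Cl)=C(C[C@H](CC=O)C(C)=C)CC1 | intermediate
9 | (1R,3R,5S)-8-ethoxy-1-hydroxy-3-(prop-1-en-2-yl)spiro[4.5]dec-7-en-6-one | C=C(C)[C@H]1C[C@@H](O)[C@]2(C1)C(=O)C=C(OCC)CC2 | intermediate
10 | 8-ethoxy-6-methyl-3-(prop-1-en-2-yl)spiro[4.5]dec-7-ene-1,6-diol (ring stereocentres as in 9; C6 carbinol epimers) | C=C(C)[C@H]1C[C@@H](O)[C@]2(C1)C(C)(O)C=C(OCC)CC2 | intermediate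
11 | (1R,3R,5R)-1-hydroxy-6-methyl-3-(prop-1-en-2-yl)spiro[4.5]dec-6-en-8-one | C=C(C)[C@H]1C[C@@H](O)[C@]2(C1)C(C)=CC(=O)CC2 | intermediate
12 | 6-methyl-3-(prop-1-en-2-yl)-1,8-bis(trimethylsilyloxy)spiro[4.5]deca-6,8-diene (stereocentres as in 11) | C=C(C)[C@H]1C[C@@H](O[Si](C)(C)C)[C@]2(C1)C(C)=CC(O[Si](C)(C)C)=CC2 | intermediate
13 | (1R,3R,5S)-1-hydroxy-6-methyl-3-(prop-1-en-2-yl)spiro[4.5]deca-6,9-dien-8-one | C=C(C)[C@H]1C[C@@H](O)[C@]2(C1)C(C)=CC(=O)C=C2 | intermediate
14 | (1S,3R,5S)-6-methyl-8-oxo-3-(prop-1-en-2-yl)spiro[4.5]deca-6,9-dien-1-yl formate | C=C(C)[C@H]1C[C@H](OC=O)[C@]2(C1)C(C)=CC(=O)C=C2 | intermediate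
15 | (1S,3R,5S)-1-hydroxy-6-methyl-3-(prop-1-en-2-yl)spiro[4.5]deca-6,9-dien-8-one | C=C(C)[C@H]1C[C@H](O)[C@]2(C1)C(C)=CC(=O)C=C2 | intermediate
16 | (1S,3R,5S,10S)-1-hydroxy-6,10-dimethyl-3-(prop-1-en-2-yl)spiro[4.5]dec-6-en-8-one | C=C(C)[C@H]1C[C@H](O)[C@]2(C1)C(C)=CC(=O)C[C@@H]2C | intermediate
17 | 3-methylbut-2-enoyl chloride | CC(C)=CC(Cl)=O | starting material
18 | (1S,3R,5S,10S)-6,10-dimethyl-8-oxo-3-(prop-1-en-2-yl)spiro[4.5]dec-6-en-1-yl 3-methylbut-2-enoate | C=C(C)[C@H]1C[C@H](OC(=O)C=C(C)C)[C@]2(C1)C(C)=CC(=O)C[C@@H]2C | intermediate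
19 | (1S,3R,5S,9S,10R)-9-(acetyloxy)-6,10-dimethyl-8-oxo-3-(prop-1-en-2-yl)spiro[4.5]dec-6-en-1-yl 3-methylbut-2-enoate | C=C(C)[C@H]1C[C@H](OC(=O)C=C(C)C)[C@]2(C1)C(C)=CC(=O)[C@@H](OC(C)=O)[C@@H]2C | target

Total step count: 11. Longest linear sequence: 11 steps (1 → 19).

Steps most likely to fail

1. Step 5 (Proposed new method). The ring-opened zwitterion may close through oxygen to a dihydrofuran, the enol silane may add at the alkene terminus instead of the ring carbon, or ionisation to a free allyl cation may erode the enantiopurity; the single acyl acceptor may also be too weak for opening at low temperature. Fallback by known chemistry, setting out from 1: the α′-lithium enolate of 1 would be alkylated with the separately prepared iodo acetal (3R)-3-(iodomethyl)-1,1-dimethoxy-4-methylpent-4-ene F1 to give 6-[(2R)-4,4-dimethoxy-2-(prop-1-en-2-yl)butyl]-3-ethoxycyclohex-2-en-1-one F2. The acetal would be hydrolysed (PPTS, wet acetone) to (3R)-3-[(4-ethoxy-2-oxocyclohex-3-en-1-yl)methyl]-4-methylpent-4-enal F3, and a titanium-mediated intramolecular aldol (TiCl4, i-Pr2NEt, CH2Cl2, −78 °C) would close the spiro ring and return to the route at 9.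

2. Step 8. Displacement at the carbinol next to the quaternary spiro carbon may not take place, with β-elimination to a cyclopentene or recovery of alcohol with retained configuration. Fallback that replaces the substitution by an oxidation–reduction, setting out from 13: the cis alcohol itself would direct the methyl transfer (AlMe3, CH2Cl2) to give (1R,3R,5S,10S)-1-hydroxy-6,10-dimethyl-3-(prop-1-en-2-yl)spiro[4.5]dec-6-en-8-one F4. Oxidation (Dess–Martin periodinane) would give (3R,5S,10S)-6,10-dimethyl-3-(prop-1-en-2-yl)spiro[4.5]dec-6-ene-1,8-dione F5. Reduction of the cyclopentanone only (NaBH4, MeOH, −40 °C; the saturated ketone should react before the hindered enone), with hydride entering anti to the new C10 methyl, would rejoin the route at 16.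

3. Step 9. The aluminium alkoxide may fragment by a retro-aldol-type cleavage of the C1–C5 bond with aromatisation of the dienone, or the methyl transfer may be slow or undirected. Fallback by a neutral tethered radical transfer, setting out from 15: silylation with (bromomethyl)chlorodimethylsilane (imidazole, CH2Cl2) would give (1S,3R,5S)-1-{[(bromomethyl)dimethylsilyl]oxy}-6-methyl-3-(prop-1-en-2-yl)spiro[4.5]deca-6,9-dien-8-one F6. Bu3SnH and AIBN (benzene, 80 °C) would close a six-membered ring by 6-exo radical addition to C10 on the face of C1, giving the bridged C10–CH2–SiMe2–O–C1 oxasilinane F7. Protodesilylation (Bu4NF, DMF, 60 °C) would leave the C10 methyl and the free alcohol, returning at 16.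

Further compounds
F1 | step 5 | (3R)-3-(iodomethyl)-1,1-dimethoxy-4-methylpent-4-ene | C=C(C)[C@H](CI)CC(OC)OC
F2 | step 5 | 6-[(2R)-4,4-dimethoxy-2-(prop-1-en-2-yl)butyl]-3-ethoxycyclohex-2-en-1-one | CCOC1=CC(=O)C(C[C@H](CC(OC)OC)C(C)=C)CC1
F3 | step 5 | (3R)-3-[(4-ethoxy-2-oxocyclohex-3-en-1-yl)methyl]-4-methylpent-4-enal | CCOC1=CC(=O)C(C[C@H](CC=O)C(C)=C)CC1
F4 | step 8 | (1R,3R,5S,10S)-1-hydroxy-6,10-dimethyl-3-(prop-1-en-2-yl)spiro[4.5]dec-6-en-8-one | C=C(C)[C@H]1C[C@@H](O)[C@]2(C1)C(C)=CC(=O)C[C@@H]2C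
F5 | step 8 | (3R,5S,10S)-6,10-dimethyl-3-(prop-1-en-2-yl)spiro[4.5]dec-6-ene-1,8-dione | C=C(C)[C@H]1CC(=O)[C@]2(C1)C(C)=CC(=O)C[C@@H]2C
F6 | step 9 | (1S,3R,5S)-1-{[(bromomethyl)dimethylsilyl]oxy}-6-methyl-3-(prop-1-en-2-yl)spiro[4.5]deca-6,9-dien-8-one | C=C(C)[C@H]1C[C@H](O[Si](C)(C)CBr)[C@]2(C1)C(C)=CC(=O)C=C2
F7 | step 9 | bridged oxasilinane from 6-exo radical cyclisation (C10–CH2–SiMe2–O–C1) | C=C(C)[C@H]1C[C@H](O[Si](C)(C)C3)[C@]2(C1)C(C)=CC(=O)C[C@@H]23
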